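Ring A, the pentasubstituted bromocatechol ring (C1 side chain, C2 benzylic carbon, C3 Br, C4 and C5 oxygens, C6 H), is disconnected across C1–C2 and C3–C4 into a 2-alkyl-4-methoxyfuran and a bromoalkynyl ketone that already carries ring B. One Diels–Alder/ring-opening operation builds ring A with every substituent in place, the furan oxygen ending as the C4 hydroxyl. The precursor pair is a benzyl-protected 2-(2-hydroxyethyl)-4-methoxyfuran and 3-bromo-1-(2,3-dibromo-4,5-dimethoxyphenyl)propynone. The step exploits the contiguous C3(Br)–C4(OH)–C5(O) array of ring A, which matches the polarity of an alkoxyfuran and a β-bromo ynone. Ketone deoxygenation, one BBr3 deprotection and sulfation of the primary alcohol finish the synthesis.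

Key step: step 10

Remark: the side-chain oxygen is carried as a benzyl ether and not as a silyl ether, because BBr3 is known to turn silyl ethers into alkyl bromides, whereas it cleaves the benzyl ether together with the methyl ethers in one operation.

Assumption: the target is drawn as the free hydrogen sulfate; it should be obtained in that form from an acidic ion-exchange resin and would be kept cold or stored as its sodium salt.

Step 1
Reactants: 1 vanillin (4-hydroxy-3-methoxybenzaldehyde)
Product: 3 2,3-dibromo-4-hydroxy-5-methoxybenzaldehyde, via 5-bromovanillin 2 (not isolated)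
Conditions: Br2 (1.05 equiv), AcOH, rt; then Fe powder (cat.), Br2 (1.2 equiv), AcOH, rt
Reagents that add atoms: bromine, BrBr
Why: Electrophilic aromatic bromination: the free phenol directs the first bromine to its open ortho position (C5 of vanillin), and FeBr3 formed from Fe and Br2 then drives the second bromine to C6, para to the methoxy group, which is the established outcome for vanillin.

Step 2
Reactants: 3 2,3-dibromo-4-hydroxy-5-methoxybenzaldehyde
Product: 4 2,3-dibromo-4,5-dimethoxybenzaldehyde
Conditions: MeI, K2CO3, DMF, rt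
Reagents that add atoms: iodomethane, CI
Why: Williamson ether synthesis: the acidic, bromine-flanked phenoxide is methylated by SN2 attack on MeI, and the aldehyde and the aryl bromides are inert to K2CO3 in DMF.

Step 3
Reactants: 4 2,3-dibromo-4,5-dimethoxybenzaldehyde; 5 ethynylmagnesium bromide
Product: 6 1-(2,3-dibromo-4,5-dimethoxyphenyl)prop-2-yn-1-ol (racemic)
Conditions: THF, 0 °C; aq. NH4Cl
Reagents that add atoms: none
Why: Grignard 1,2-addition of the alkynyl nucleophile to the aldehyde should outrun any halogen–magnesium exchange at 0 °C; the new carbinol stereocentre forms as a racemate and is erased in step 4.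

Step 4
Reactants: 6 1-(2,3-dibromo-4,5-dimethoxyphenyl)prop-2-yn-1-ol
Product: 7 1-(2,3-dibromo-4,5-dimethoxyphenyl)prop-2-yn-1-one
Conditions: Dess–Martin periodinane, CH2Cl2, 0 °C → rt
Reagents that add atoms: none
Why: Dess–Martin oxidation of a benzylic, propargylic secondary alcohol is fast under neutral conditions and leaves the terminal alkyne and the aryl bromides untouched.

Step 5
Reactants: 7 1-(2,3-dibromo-4,5-dimethoxyphenyl)prop-2-yn-1-one
Product: 8 3-bromo-1-(2,3-dibromo-4,5-dimethoxyphenyl)prop-2-yn-1-one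
Conditions: NBS (1.1 equiv), AgNO3 (10 mol%), acetone, rt, dark
Reagents that add atoms: N-bromosuccinimide, O=C1CCC(=O)N1Br
Why: Silver-catalysed electrophilic bromination of a terminal alkyne: AgNO3 forms the silver acetylide, which NBS brominates at carbon, while the deactivated dibromoarene should not be ring-brominated under these conditions.

Step 6
Reactants: 9 benzyl 3-butynyl ether (4-benzyloxybut-1-yne); 10 (tert-butyldimethylsilyloxy)acetaldehyde
Product: 12 6-(benzyloxy)-1-[(tert-butyldimethylsilyl)oxy]hex-3-yn-2-ol (racemic), via lithium acetylide 11 (not isolated)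
Conditions: n-BuLi, THF, −78 °C; then 10, −78 → 0 °C; aq. NH4Cl
Reagents that add atoms: none
Why: Deprotonation of the terminal alkyne, the most acidic C–H, and 1,2-addition of the lithium acetylide to the α-silyloxy aldehyde; the carbinol stereocentre is racemic and is removed in step 7.

Step 7
Reactants: 12 6-(benzyloxy)-1-[(tert-butyldimethylsilyl)oxy]hex-3-yn-2-ol
Product: 13 6-(benzyloxy)-1-[(tert-butyldimethylsilyl)oxy]hex-3-yn-2-one
Conditions: Dess–Martin periodinane, CH2Cl2, 0 °C → rt
Reagents that add atoms: none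
Why: Dess–Martin oxidation of the propargylic alcohol to the ynone under neutral conditions that keep the silyl and benzyl ethers intact.

Step 8
Reactants: 13 6-(benzyloxy)-1-[(tert-butyldimethylsilyl)oxy]hex-3-yn-2-one
Product: 16 5-[2-(benzyloxy)ethyl]furan-3(2H)-one, via silyl enaminone 14 (not isolated), via hydroxy enaminone 15 (not isolated)
Conditions: Et2NH (1.5 equiv), EtOH, rt; then 1 M aq. HCl, THF, rt
Reagents that add atoms: none
Why: Aza-Michael addition of Et2NH masks the ynone as a vinylogous amide, aqueous acid then cleaves the primary silyl ether, and the freed hydroxyl closes the five-membered ring by addition–elimination at the iminium carbon (5-exo-trig) with loss of Et2NH, the classical amine-mediated 3(2H)-furanone synthesis from α'-hydroxy ynones.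

Step 9
Reactants: 16 5-[2-(benzyloxy)ethyl]furan-3(2H)-one
Product: 18 2-[2-(benzyloxy)ethyl]-4-methoxyfuran, via potassium furanolate 17 (not isolated)
Conditions: KN(SiMe3)2 (1.05 equiv), THF–DMPU, −78 °C; then MeOTf (1.05 equiv), −78 → 0 °C
Reagents that add atoms: methyl trifluoromethanesulfonate, COS(=O)(=O)C(F)(F)F
Why: Enolate O-alkylation: kinetic deprotonation at C2 gives the aromatic potassium furan-3-olate, whose oxygen should be methylated by the hard electrophile MeOTf in a dipolar medium, as in the conversion of benzofuran-3(2H)-ones into 3-methoxybenzofurans.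

Step 10
Reactants: 18 2-[2-(benzyloxy)ethyl]-4-methoxyfuran; 8 3-bromo-1-(2,3-dibromo-4,5-dimethoxyphenyl)prop-2-yn-1-one
Product: 20 {6-[2-(benzyloxy)ethyl]-2-bromo-3-hydroxy-4-methoxyphenyl}(2,3-dibromo-4,5-dimethoxyphenyl)methanone, via oxanorbornadiene 19 (not isolated)
Conditions: PhMe, 25 → 60 °C, dark, argon; then TFA (10 mol%), CH2Cl2, 0 °C
Reagents that add atoms: none
Why: An asynchronous, normal-electron-demand [4+2] cycloaddition joins the four furan carbons of 18 to the ynone triple bond of 8, forming C4–C3 and C1–C2 of ring A and giving the 7-oxanorbornadiene 19. The closest known reaction type is the Diels–Alder reaction of 3-alkoxyfurans and of furans with 3-halopropiolates, followed by acid-promoted opening of the 7-oxanorbornadiene to a phenol. Ring A is closed by this intermolecular suprafacial cycloaddition as a six-membered carbocycle, after which trace acid ionizes the C1–O bridge bond to a cation that is tertiary and vinylogously stabilized by the C5 methoxy group, and loss of the C4 proton aromatizes the ring with the former furan oxygen as the C4 hydroxyl. No stereocentre remains, since the two bridgehead centres of racemic 19 are erased on aromatization. The step needs regioselectivity, and polarity matching should secure it: the furan carbon between the ring oxygen and the methoxy-bearing carbon is the most nucleophilic terminus and bonds to the bromine-bearing β-carbon of the ynone, so that Br lands at C3 beside the C4 hydroxyl and the aroyl group at C2 beside the side chain. The direction of ring opening is also set by the substrate, because cleavage of the C4–O bond instead would place the cation next to the acyl-bearing alkene and only cross-conjugated to the methoxy group.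

Step 11
Reactants: 20 {6-[2-(benzyloxy)ethyl]-2-bromo-3-hydroxy-4-methoxyphenyl}(2,3-dibromo-4,5-dimethoxyphenyl)methanone
Product: 21 4-[2-(benzyloxy)ethyl]-2-bromo-3-[(2,3-dibromo-4,5-dimethoxyphenyl)methyl]-6-methoxyphenol
Conditions: Et3SiH (4 equiv), TFA–CH2Cl2 (1:1), 0 °C → rt
Reagents that add atoms: none
Why: Ionic hydrogenation: the protonated diaryl ketone and then the diarylmethyl cation, stabilized by a para methoxy group on each ring, each accept hydride from Et3SiH, and any side-chain debenzylation through a transient isochroman is harmless because both products converge on 22 in step 12.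

Step 12
Reactants: 21 4-[2-(benzyloxy)ethyl]-2-bromo-3-[(2,3-dibromo-4,5-dimethoxyphenyl)methyl]-6-methoxyphenol
Product: 22 3-bromo-4-[(2,3-dibromo-4,5-dihydroxyphenyl)methyl]-5-(2-hydroxyethyl)benzene-1,2-diol
Conditions: BBr3 (8 equiv), CH2Cl2, −78 → 0 °C; MeOH then H2O, 0 °C
Reagents that add atoms: none
Why: Lewis-acid ether cleavage: BBr3 coordinates the three aryl methyl ethers and the benzyl ether and bromide attacks the methyl and benzylic carbons, while holding the temperature at or below 0 °C should let the primary alkoxyborane be hydrolysed to the alcohol instead of being converted into the bromide.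

Step 13
Reactants: 22 3-bromo-4-[(2,3-dibromo-4,5-dihydroxyphenyl)methyl]-5-(2-hydroxyethyl)benzene-1,2-diol
Product: 24 2-{3-bromo-2-[(2,3-dibromo-4,5-dihydroxyphenyl)methyl]-4,5-dihydroxyphenyl}ethyl hydrogen sulfate, via pyridinium sulfate 23 (not isolated)
Conditions: SO3·pyridine (1.1 equiv), DMF, 0 °C → rt; then Dowex 50W (H+ form), H2O–MeOH, 0 °C
Reagents that add atoms: sulfur trioxide–pyridine complex, [O-]S(=O)(=O)[n+]1ccccc1
Why: O-sulfation by SO3 transfer: without added base the unhindered primary aliphatic hydroxyl should be far more nucleophilic than the four un-ionized, bromine-deactivated and hydrogen-bonded catechol hydroxyls, in line with the known preference of SO3–amine complexes for alcohols over phenols, and acidic ion exchange then gives the hydrogen sulfate.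

Compound list
1 | vanillin (4-hydroxy-3-methoxybenzaldehyde) | COc1cc(C=O)ccc1O | starting material
2 | 5-bromovanillin (3-bromo-4-hydroxy-5-methoxybenzaldehyde) | COc1cc(C=O)cc(Br)c1O | intermediate
3 | 2,3-dibromo-4-hydroxy-5-methoxybenzaldehyde | COc1cc(C=O)c(Br)c(Br)c1O | intermediate
4 | 2,3-dibromo-4,5-dimethoxybenzaldehyde | COc1cc(C=O)c(Br)c(Br)c1OC | intermediate
5 | ethynylmagnesium bromide | C#C[Mg]Br | starting material
6 | 1-(2,3-dibromo-4,5-dimethoxyphenyl)prop-2-yn-1-ol, racemic | COc1cc(C(O)C#C)c(Br)c(Br)c1OC | intermediate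
7 | 1-(2,3-dibromo-4,5-dimethoxyphenyl)prop-2-yn-1-one | COc1cc(C(=O)C#C)c(Br)c(Br)c1OC | intermediate
8 | 3-bromo-1-(2,3-dibromo-4,5-dimethoxyphenyl)prop-2-yn-1-one | COc1cc(C(=O)C#CBr)c(Br)c(Br)c1OC | intermediate
9 | benzyl 3-butynyl ether (4-benzyloxybut-1-yne) | C#CCCOCc1ccccc1 | starting material
10 | (tert-butyldimethylsilyloxy)acetaldehyde | O=CCO[Si](C)(C)C(C)(C)C | starting material
11 | lithium acetylide of 9, (4-benzyloxybut-1-yn-1-yl)lithium | [Li]C#CCCOCc1ccccc1 | intermediate
12 | 6-(benzyloxy)-1-[(tert-butyldimethylsilyl)oxy]hex-3-yn-2-ol, racemic | CC(C)(C)[Si](C)(C)OCC(O)C#CCCOCc1ccccc1 | intermediate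
13 | 6-(benzyloxy)-1-[(tert-butyldimethylsilyl)oxy]hex-3-yn-2-one | CC(C)(C)[Si](C)(C)OCC(=O)C#CCCOCc1ccccc1 | intermediate
14 | (E)-6-(benzyloxy)-1-[(tert-butyldimethylsilyl)oxy]-4-(diethylamino)hex-3-en-2-one (silyl enaminone) | CCN(CC)/C(CCOCc1ccccc1)=C/C(=O)CO[Si](C)(C)C(C)(C)C | intermediate
15 | (E)-6-(benzyloxy)-4-(diethylamino)-1-hydroxyhex-3-en-2-one (hydroxy enaminone) | CCN(CC)/C(CCOCc1ccccc1)=C/C(=O)CO | intermediate
16 | 5-[2-(benzyloxy)ethyl]furan-3(2H)-one | O=C1COC(CCOCc2ccccc2)=C1 | intermediate
17 | potassium 5-[2-(benzyloxy)ethyl]furan-3-olate | [K+].[O-]c1coc(CCOCc2ccccc2)c1 | intermediate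
18 | 2-[2-(benzyloxy)ethyl]-4-methoxyfuran | COc1coc(CCOCc2ccccc2)c1 | intermediate
19 | {1-[2-(benzyloxy)ethyl]-3-bromo-5-methoxy-7-oxabicyclo[2.2.1]hepta-2,5-dien-2-yl}(2,3-dibromo-4,5-dimethoxyphenyl)methanone, racemic, bridgeheads tied cis by the oxygen bridge | COC1=CC2(CCOCc3ccccc3)OC1C(Br)=C2C(=O)c1cc(OC)c(OC)c(Br)c1Br | intermediate
20 | {6-[2-(benzyloxy)ethyl]-2-bromo-3-hydroxy-4-methoxyphenyl}(2,3-dibromo-4,5-dimethoxyphenyl)methanone | COc1cc(CCOCc2ccccc2)c(C(=O)c2cc(OC)c(OC)c(Br)c2Br)c(Br)c1O | intermediate
21 | 4-[2-(benzyloxy)ethyl]-2-bromo-3-[(2,3-dibromo-4,5-dimethoxyphenyl)methyl]-6-methoxyphenol | COc1cc(CCOCc2ccccc2)c(Cc2cc(OC)c(OC)c(Br)c2Br)c(Br)c1O | intermediate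
22 | 3-bromo-4-[(2,3-dibromo-4,5-dihydroxyphenyl)methyl]-5-(2-hydroxyethyl)benzene-1,2-diol | OCCc1cc(O)c(O)c(Br)c1Cc1cc(O)c(O)c(Br)c1Br | intermediate
23 | pyridinium 2-{3-bromo-2-[(2,3-dibromo-4,5-dihydroxyphenyl)methyl]-4,5-dihydroxyphenyl}ethyl sulfate | [O-]S(=O)(=O)OCCc1cc(O)c(O)c(Br)c1Cc1cc(O)c(O)c(Br)c1Br.c1cc[nH+]cc1 | intermediate
24 | 2-{3-bromo-2-[(2,3-dibromo-4,5-dihydroxyphenyl)methyl]-4,5-dihydroxyphenyl}ethyl hydrogen sulfate (CNP0136879.0) | O=S(=O)(O)OCCc1cc(O)c(O)c(Br)c1Cc1cc(O)c(O)c(Br)c1Br | target

Total step count: 13.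
Longest linear sequence: 9 steps (steps 1–5 and 10–13, from vanillin); the furan branch (steps 6–9) joins at step 10.

Steps most likely to fail

Step 10. The electron-rich furan may attack the bromine of the bromoalkyne or substitute it by addition–elimination faster than it cycloadds, and the labile methoxyfuran may decompose before it is consumed. The fallback takes the bromine out of the dienophile and introduces it afterwards. It sets out from the terminal ynone 7 and the furan 18: the same cycloaddition (PhMe, 25 → 60 °C) should give {1-[2-(benzyloxy)ethyl]-5-methoxy-7-oxabicyclo[2.2.1]hepta-2,5-dien-2-yl}(2,3-dibromo-4,5-dimethoxyphenyl)methanone F1, which trace acid should open to {2-[2-(benzyloxy)ethyl]-5-hydroxy-4-methoxyphenyl}(2,3-dibromo-4,5-dimethoxyphenyl)methanone F2, in which C3 still bears hydrogen. Bromination ortho to the phenolic hydroxyl (NBS, cat. i-Pr2NH, CH2Cl2, 0 °C) should then take the one open position activated by the free OH, as in the bromination of isovanillin at its 2-position, and the fallback comes back to the route at 20.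

Step 13. Sulfation may spread to the phenolic hydroxyls or run past the monosulfate, and the free catechols may oxidize during work-up. The fallback masks the catechols first and sets out from 22. Ketalization of both catechols (2,2-dimethoxypropane, cat. TsOH, PhMe, reflux) should give 2-{7-bromo-6-[(6,7-dibromo-2,2-dimethyl-1,3-benzodioxol-5-yl)methyl]-2,2-dimethyl-1,3-benzodioxol-5-yl}ethanol F3, whose only free hydroxyl is then sulfated (SO3·pyridine, pyridine, rt) to pyridinium 2-{7-bromo-6-[(6,7-dibromo-2,2-dimethyl-1,3-benzodioxol-5-yl)methyl]-2,2-dimethyl-1,3-benzodioxol-5-yl}ethyl sulfate F4. Aqueous TFA at 0 °C → rt, followed by the same acidic resin, should remove both acetonides, and the fallback comes back to the route at 24.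

Step 9. The ambident furanolate may be methylated at C2 instead of at oxygen, and the acid- and air-sensitive methoxyfuran may be lost on isolation. The fallback replaces the methyl group by a silyl group, put on by soft enolization, which is reliably O-selective, and sets out from 16. Treatment with TIPSOTf and Et3N (CH2Cl2, 0 °C) should give ({5-[2-(benzyloxy)ethyl]furan-3-yl}oxy)triisopropylsilane F5. F5 takes the place of 18 in the cycloaddition with 8 and should give {1-[2-(benzyloxy)ethyl]-3-bromo-5-[(triisopropylsilyl)oxy]-7-oxabicyclo[2.2.1]hepta-2,5-dien-2-yl}(2,3-dibromo-4,5-dimethoxyphenyl)methanone F6. Work-up with aqueous HCl in THF should hydrolyse the silyl enol ether and open the bridge to {6-[2-(benzyloxy)ethyl]-2-bromo-3,4-dihydroxyphenyl}(2,3-dibromo-4,5-dimethoxyphenyl)methanone F7. Ionic hydrogenation (Et3SiH, TFA, CH2Cl2) should give 5-[2-(benzyloxy)ethyl]-3-bromo-4-[(2,3-dibromo-4,5-dimethoxyphenyl)methyl]benzene-1,2-diol F8, and BBr3 (CH2Cl2, −78 → 0 °C) brings the fallback back to the route at 22.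

Further compounds
F1 | step 10 | {1-[2-(benzyloxy)ethyl]-5-methoxy-7-oxabicyclo[2.2.1]hepta-2,5-dien-2-yl}(2,3-dibromo-4,5-dimethoxyphenyl)methanone, racemic | COC1=CC2(CCOCc3ccccc3)OC1C=C2C(=O)c1cc(OC)c(OC)c(Br)c1Br
F2 | step 10 | {2-[2-(benzyloxy)ethyl]-5-hydroxy-4-methoxyphenyl}(2,3-dibromo-4,5-dimethoxyphenyl)methanone | COc1cc(CCOCc2ccccc2)c(cc1O)C(=O)c1cc(OC)c(OC)c(Br)c1Br
F3 | step 13 | 2-{7-bromo-6-[(6,7-dibromo-2,2-dimethyl-1,3-benzodioxol-5-yl)methyl]-2,2-dimethyl-1,3-benzodioxol-5-yl}ethanol | OCCc1cc2OC(C)(C)Oc2c(Br)c1Cc1cc2OC(C)(C)Oc2c(Br)c1Br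
F4 | step 13 | pyridinium 2-{7-bromo-6-[(6,7-dibromo-2,2-dimethyl-1,3-benzodioxol-5-yl)methyl]-2,2-dimethyl-1,3-benzodioxol-5-yl}ethyl sulfate | [O-]S(=O)(=O)OCCc1cc2OC(C)(C)Oc2c(Br)c1Cc1cc2OC(C)(C)Oc2c(Br)c1Br.c1cc[nH+]cc1
F5 | step 9 | ({5-[2-(benzyloxy)ethyl]furan-3-yl}oxy)triisopropylsilane | CC(C)[Si](Oc1coc(CCOCc2ccccc2)c1)(C(C)C)C(C)C
F6 | step 9 | {1-[2-(benzyloxy)ethyl]-3-bromo-5-[(triisopropylsilyl)oxy]-7-oxabicyclo[2.2.1]hepta-2,5-dien-2-yl}(2,3-dibromo-4,5-dimethoxyphenyl)methanone, racemic | CC(C)[Si](OC1=CC2(CCOCc3ccccc3)OC1C(Br)=C2C(=O)c1cc(OC)c(OC)c(Br)c1Br)(C(C)C)C(C)C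
F7 | step 9 | {6-[2-(benzyloxy)ethyl]-2-bromo-3,4-dihydroxyphenyl}(2,3-dibromo-4,5-dimethoxyphenyl)methanone | Oc1cc(CCOCc2ccccc2)c(C(=O)c2cc(OC)c(OC)c(Br)c2Br)c(Br)c1O
F8 | step 9 | 5-[2-(benzyloxy)ethyl]-3-bromo-4-[(2,3-dibromo-4,5-dimethoxyphenyl)methyl]benzene-1,2-diol | Oc1cc(CCOCc2ccccc2)c(Cc2cc(OC)c(OC)c(Br)c2Br)c(Br)c1O
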